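3 questions stand on ochre and green, one charge read at two times.

| flask | substrate | temperature | remark | time |
|---|---|---|---|---|
| dusk | 5 mM | 20 °C | run made earlier |  |
| summer | 7.5 mM | 31 °C | run made earlier |  |
| ochre | 10 mM | 25 °C |  | 25 min |
| green | 10 mM | 25 °C |  | 50 min |

| run | time / min | single ring / % |
|---|---|---|
| dusk | 5.00 | 4.7 |
| dusk | 12.0 | 10.0 |
| dusk | 25.0 | 18.2 |
| dusk | 60.0 | 32.2 |
| summer | 15.0 | 31.9 |
| summer | 30.0 | 48.3 |
| summer | 50.0 | 62.6 |
| summer | 60.0 | 66.7 |

(each reading ± 0.5 percentage points)

- which of the two ends with the higher amount of single ring, in percent of the substrate charged ("neither" if they lie within 2 percentage points) (ochre / green / neither)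
- single ring at the end, in percent of the substrate charged, ochre
- single ring at the end, in percent of the substrate charged, green



Suppose single ring approaches a plateau as first-order relaxation with constant k, and call n = kt the turnovers made by time t. The doubling gain, the reading at twice a time over the reading at that time, is then one plus e^(−n), whatever the plateau. Summer's pair at 30.0 min and 60.0 min gives 0.0322 min⁻¹, and dusk's 12.0 min and 25.0 min, taken as such a pair, give 0.0165 min⁻¹. This separate reckoning sets the difference in charge aside and interpolates on temperature to 0.0236 min⁻¹, so ochre is estimated at 0.591 turnovers and the doubling gain, green over ochre, at 1.55. Scaled on dusk's reading of 18.2 %, as a stand-in for ochre, the lead estimated for green is 10 percentage points, above the margin of 2 points, so this reckoning names green.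

The forecast says green, with 32 % and 47 %, a gain of 1.47, by “I take values in between”; the reckoned gain differs slightly.

The flask gives green, with 26.0 % in ochre and 39.5 % in green, a gain of 1.52 against the reckoned 1.55.

    substrate → single ring (k = 0.0190 min⁻¹, Ea = 86.0 kJ mol⁻¹)
    2 substrate → open dimer (k = 0.950 M⁻¹ min⁻¹, Ea = 55.0 kJ mol⁻¹)
    open dimer → ring dimer (k = 0.0980 min⁻¹, Ea = 93.0 kJ mol⁻¹)
    2 substrate → homo dimer (k = 0.00200 M⁻¹ min⁻¹, Ea = 75.0 kJ mol⁻¹)
    substrate ⇌ dormant form (K = 0.590, k = 0.0410 min⁻¹, Ea = 91.0 kJ mol⁻¹, ΔH = −24.0 kJ mol⁻¹)
    substrate + open dimer → open trimer (k = 1.00 M⁻¹ min⁻¹, Ea = 71.0 kJ mol⁻¹)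
    (constants at 25 °C)

In green, half of the turnover to dormant form was done by 2.50 min, a pre-equilibrium with relaxation half-life 6.27 min by this step alone, shorter than the half-life of 36 min of substrate by the making of single ring alone. Dormant form then fell from 23.1 % at 25.0 min to 17.1 % at 50.0 min while substrate fell to 23.4 % and single ring rose. In the first-order reckoning the gain minus one is the share of the way to the plateau still open at 25 min, so from ochre's 26.0 % the gain 1.55 reckons 22.0 % of single ring for the neighbour of green stopped at 20 min, which held 22.6 %.

All runs were computed for an exercise.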